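**Retrosynthetic overview**
- Carbon sources: geranyl acetate 1 (C1–C6, C9, C10, C14, C15), methyl propiolate 2 (C7, C8 and a traceless ester carbon) and methyl pyruvate 3 (C11–C13, OMe); Ac2O supplies the acetate.
- Last disconnections: the C2 ketone (allylic oxidation of the 3-ene) and the C7–C11 bond (catalyst-controlled Mukaiyama aldol of a ring B silyl enol ether with methyl pyruvate, setting C7 and C11), leading back to a 12-carbon trinor-eudesmane hydroxy ketone.
- Second ring (decalin, C5–C10 bond): epoxide-triggered transannular cyclisation of a ten-membered 1,10-epoxy-4-ene, the laboratory form of the germacrene-to-eudesmane step; it sets C1, C5 and C10.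
- First ring (ten-membered, C6–C7 bond): an allyl cation equivalent (π-allylpalladium from the allylic acetate end) is captured by an enamine carbon, the counterpart of farnesyl diphosphate ionisation and ring closure.
- Absolute configuration comes from one Sharpless epoxidation of 8-hydroxygeranyl acetate; ring order: ten-membered ring first, then transannular closure to the trans-decalin.

Assumption: atoms carry germacrane/eudesmane numbers (C1–C15) throughout, also in open-chain and trinor intermediates; the target is read as methyl (1R,5R,7R,10S,11S)-1-acetoxy-11-hydroxy-2,8-dioxoeudesm-3-en-12-oate (trans-decalin, C7 side chain anti to the C10 methyl).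

**Step 1**
Reactants: 1 geranyl acetate
Product: 4 (2E,6E)-8-hydroxy-3,7-dimethylocta-2,6-dien-1-yl acetate
Conditions: SeO2 (10 mol%), t-BuOOH, CH2Cl2, 0 °C to rt
Reagents that add atoms: tert-butyl hydroperoxide, CC(C)(C)OO
Why: Sharpless–Umbreit SeO2/t-BuOOH allylic oxidation (ene reaction then [2,3]-shift) hydroxylates only the trans methyl group (future C9) of the electron-richer 6,7-alkene with retention of E geometry, the 2,3-alkene being deactivated by the allylic acetate.

**Step 2**
Reactants: 4 (2E,6E)-8-hydroxy-3,7-dimethylocta-2,6-dien-1-yl acetate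
Product: 5 (2E)-5-[(2S,3S)-3-(hydroxymethyl)-3-methyloxiran-2-yl]-3-methylpent-2-en-1-yl acetate
Conditions: Ti(OiPr)4 (10 mol%), L-(+)-diethyl tartrate (12 mol%), t-BuOOH, 4 Å MS, CH2Cl2, −20 °C
Reagents that add atoms: tert-butyl hydroperoxide, CC(C)(C)OO
Why: Sharpless asymmetric epoxidation with the L-(+)-tartrate catalyst epoxidises only the allylic alcohol alkene and gives the (2S,3S)-epoxy alcohol, which fixes C10 (S) and C1 (S) of the later rings.

**Step 3**
Reactants: 5 (2E)-5-[(2S,3S)-3-(hydroxymethyl)-3-methyloxiran-2-yl]-3-methylpent-2-en-1-yl acetate; 2 methyl propiolate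
Product: 7 methyl 4-[(2S,3S)-3-[(3E)-5-acetoxy-3-methylpent-3-en-1-yl]-2-methyloxiran-2-yl]but-2-ynoate, via epoxy triflate 6 (not isolated)
Conditions: Tf2O, 2,6-lutidine, CH2Cl2, −78 °C; then LiC≡CCO2Me (from 2 and LiN(SiMe3)2, THF, −78 °C), DMPU, −78 to −30 °C
Reagents that add atoms: none
Why: Triflation followed by SN2 alkylation of a lithium acetylide by the primary epoxy triflate (epoxy triflate coupling) joins C8 and C7 to C9 without touching the epoxide stereocenters or the allylic acetate.

**Step 4**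
Reactants: 7 methyl 4-[(2S,3S)-3-[(3E)-5-acetoxy-3-methylpent-3-en-1-yl]-2-methyloxiran-2-yl]but-2-ynoate
Product: 10 methyl (1S,10S,4E)-1,10-epoxy-8-oxo-11,12,13-trinorgermacr-4-ene-7-carboxylate (C7 epimers), via enamino ester 8 (not isolated), via ten-membered enamine 9 (not isolated)
Conditions: pyrrolidine (1.0 equiv), THF, rt; then Pd(PPh3)4 (10 mol%), THF, 60 °C, 2 mM (syringe pump); then aq. AcOH/NaOAc (pH 5), rt
Reagents that add atoms: water, O
Why: Proposed new method: conjugate addition of pyrrolidine turns the ynoate into a neutral push–pull enamine whose C7 carbon captures, at the primary terminus C6, the π-allylpalladium cation that zerovalent palladium generates from the allylic acetate (syn π-allyl keeps the 4E alkene, high dilution favours the ten-membered over the eight-membered mode), and mild hydrolysis releases the β-keto ester, the closest known reactions being the Tsuji–Trost allylation of enamines and palladium-mediated allylic alkylation macrocyclisations of β-keto esters.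

**Step 5**
Reactants: 10 methyl (1S,10S,4E)-1,10-epoxy-8-oxo-11,12,13-trinorgermacr-4-ene-7-carboxylate
Product: 11 methyl (1S,5R,10S)-1-hydroxy-8-oxo-11,12,13-trinoreudesm-3-ene-7-carboxylate (C7 epimers)
Conditions: BF3·OEt2 (0.3 equiv), CH2Cl2, −78 to −30 °C
Reagents that add atoms: none
Why: Epoxide-initiated transannular cation–olefin cyclisation as known for 1,10-epoxygermacrenes: C5 of the E-4,5-alkene attacks C10 anti to the breaking C–O bond through the crossed chair–chair conformer, so C10 is inverted, C1 is retained, C5 is formed as the trans-decalin, and the C4 cation loses a C3 proton to give the 3-ene.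

**Step 6**
Reactants: 11 methyl (1S,5R,10S)-1-hydroxy-8-oxo-11,12,13-trinoreudesm-3-ene-7-carboxylate
Product: 12 (1S,5R,10S)-1-hydroxy-11,12,13-trinoreudesm-3-en-8-one
Conditions: LiCl, H2O, DMSO, 130 °C
Reagents that add atoms: none
Why: Krapcho dealkoxycarbonylation (chloride SN2 at the ester methyl, loss of CO2, protonation) removes the activating ester and leaves C7 as CH2 with no stereocenter affected.

**Step 7**
Reactants: 12 (1S,5R,10S)-1-hydroxy-11,12,13-trinoreudesm-3-en-8-one
Product: 13 (1S,5R,10S)-1-acetoxy-11,12,13-trinoreudesm-3-en-8-one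
Conditions: Ac2O, pyridine, DMAP (cat.), CH2Cl2, rt
Reagents that add atoms: acetic anhydride, CC(=O)OC(C)=O
Why: DMAP-catalysed acetylation of the only hydroxyl group proceeds with retention at C1.

**Step 8**
Reactants: 13 (1S,5R,10S)-1-acetoxy-11,12,13-trinoreudesm-3-en-8-one
Product: 14 (1S,5R,10S)-1-acetoxy-8-(trimethylsilyloxy)-11,12,13-trinoreudesma-3,7-diene
Conditions: Me3SiOTf, Et3N, CH2Cl2, 0 °C
Reagents that add atoms: trimethylsilyl trifluoromethanesulfonate, C[Si](C)(C)OS(=O)(=O)C(F)(F)F
Why: Silyl enol ether formation by soft enolisation goes toward C7 and not toward C9 next to the quaternary C10 (the same preference by which 2-oxo-5α-steroids enolise to the 2-ene), and the acetate is not enolised.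

**Step 9**
Reactants: 14 (1S,5R,10S)-1-acetoxy-8-(trimethylsilyloxy)-11,12,13-trinoreudesma-3,7-diene; 3 methyl pyruvate
Product: 16 methyl (1S,5R,7R,10S,11S)-1-acetoxy-11-hydroxy-8-oxoeudesm-3-en-12-oate, via silyl ether 15 (not isolated)
Conditions: Cu(OTf)2 (10 mol%), (S,S)-t-Bu-box (2,2'-(propane-2,2-diyl)bis[(4S)-4-tert-butyl-4,5-dihydro-1,3-oxazole], 11 mol%), THF, −78 °C; then 1 M HCl, THF, 0 °C
Reagents that add atoms: none
Why: Catalytic enantioselective Mukaiyama aldol addition to bidentately bound pyruvate: the divalent copper bis(oxazoline) complex leaves only the Si face of the ketone open (11S; the (R,R)-ligand would give 11R), the enol ether is attacked axially at C7 on the face anti to the axial C10 methyl (7R), and dilute acid removes the transferred silyl group.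

**Step 10**
Reactants: 16 methyl (1S,5R,7R,10S,11S)-1-acetoxy-11-hydroxy-8-oxoeudesm-3-en-12-oate
Product: 17 methyl (1R,5R,7R,10S,11S)-1-acetoxy-11-hydroxy-2,8-dioxoeudesm-3-en-12-oate
Conditions: Rh2(cap)4 (cap = caprolactamate C6H10NO, 1 mol%), t-BuOOH (5 equiv), 1,2-dichloroethane, 40 °C
Reagents that add atoms: tert-butyl hydroperoxide, CC(C)(C)OO
Why: Dirhodium caprolactamate/t-BuOOH allylic oxidation (hydrogen abstraction by tert-butylperoxyl radicals, as in 5-ene steroid to 7-ketone conversions) oxidises the ring CH2 next to the less substituted alkene carbon (C2) to the conjugated 3-en-2-one without changing any stereocenter, C1 becoming R only through the change in substituent priority.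

**Compound list**
1 | geranyl acetate, (2E)-3,7-dimethylocta-2,6-dien-1-yl acetate | CC(=O)OC/C=C(\C)CCC=C(C)C | starting material
2 | methyl propiolate | C#CC(=O)OC | starting material
3 | methyl pyruvate | CC(=O)C(=O)OC | starting material
4 | (2E,6E)-8-hydroxy-3,7-dimethylocta-2,6-dien-1-yl acetate | CC(=O)OC/C=C(\C)CC/C=C(\C)CO | intermediate
5 | (2E)-5-[(2S,3S)-3-(hydroxymethyl)-3-methyloxiran-2-yl]-3-methylpent-2-en-1-yl acetate | CC(=O)OC/C=C(\C)CC[C@@H]1O[C@@]1(C)CO | intermediate
6 | epoxy triflate, (2E)-3-methyl-5-[(2S,3S)-3-methyl-3-(trifluoromethanesulfonyloxymethyl)oxiran-2-yl]pent-2-en-1-yl acetate (formed in the flask) | CC(=O)OC/C=C(\C)CC[C@@H]1O[C@@]1(C)COS(=O)(=O)C(F)(F)F | intermediate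
7 | methyl 4-[(2S,3S)-3-[(3E)-5-acetoxy-3-methylpent-3-en-1-yl]-2-methyloxiran-2-yl]but-2-ynoate | CC(=O)OC/C=C(\C)CC[C@@H]1O[C@@]1(C)CC#CC(=O)OC | intermediate
8 | enamino ester, methyl (2E)-4-[(2S,3S)-3-[(3E)-5-acetoxy-3-methylpent-3-en-1-yl]-2-methyloxiran-2-yl]-3-(pyrrolidin-1-yl)but-2-enoate (formed in the flask) | CC(=O)OC/C=C(\C)CC[C@@H]1O[C@@]1(C)C/C(N2CCCC2)=C\C(=O)OC | intermediate
9 | ten-membered enamine, methyl (1S,10S,4E)-1,10-epoxy-8-(pyrrolidin-1-yl)-11,12,13-trinorgermacra-4,7-diene-7-carboxylate (formed in the flask) | COC(=O)C1=C(N3CCCC3)C[C@]2(C)O[C@H]2CC/C(C)=C/C1 | intermediate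
10 | methyl (1S,10S,4E)-1,10-epoxy-8-oxo-11,12,13-trinorgermacr-4-ene-7-carboxylate (C7 epimers) | COC(=O)C1C(=O)C[C@]2(C)O[C@H]2CC/C(C)=C/C1 | intermediate
11 | methyl (1S,5R,10S)-1-hydroxy-8-oxo-11,12,13-trinoreudesm-3-ene-7-carboxylate (C7 epimers) | COC(=O)C1C[C@@H]2C(C)=CC[C@H](O)[C@@]2(C)CC1=O | intermediate
12 | (1S,5R,10S)-1-hydroxy-11,12,13-trinoreudesm-3-en-8-one | C1C[C@@H]2C(C)=CC[C@H](O)[C@@]2(C)CC1=O | intermediate
13 | (1S,5R,10S)-1-acetoxy-11,12,13-trinoreudesm-3-en-8-one | C1C[C@@H]2C(C)=CC[C@H](OC(C)=O)[C@@]2(C)CC1=O | intermediate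
14 | (1S,5R,10S)-1-acetoxy-8-(trimethylsilyloxy)-11,12,13-trinoreudesma-3,7-diene | C[Si](C)(C)OC1=CC[C@@H]2C(C)=CC[C@H](OC(C)=O)[C@@]2(C)C1 | intermediate
15 | silyl ether, methyl (1S,5R,7R,10S,11S)-1-acetoxy-8-oxo-11-(trimethylsilyloxy)eudesm-3-en-12-oate (formed in the flask) | COC(=O)[C@@](C)(O[Si](C)(C)C)[C@H]1C[C@@H]2C(C)=CC[C@H](OC(C)=O)[C@@]2(C)CC1=O | intermediate
16 | methyl (1S,5R,7R,10S,11S)-1-acetoxy-11-hydroxy-8-oxoeudesm-3-en-12-oate | COC(=O)[C@@](C)(O)[C@H]1C[C@@H]2C(C)=CC[C@H](OC(C)=O)[C@@]2(C)CC1=O | intermediate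
17 | methyl (1R,5R,7R,10S,11S)-1-acetoxy-11-hydroxy-2,8-dioxoeudesm-3-en-12-oate | COC(=O)[C@@](C)(O)[C@H]1C[C@@H]2C(C)=CC(=O)[C@H](OC(C)=O)[C@@]2(C)CC1=O | target

**Totals**
Total step count: 10. Longest linear sequence: 10 steps (1 to 17).

**Steps most likely to fail**

Step 4 (ten-membered ring closure; oligomerisation or too weak a nucleophile). The fallback sets out from 7. Pyrrolidine addition followed by aqueous acetic acid hydrolysis gives the open-chain β-keto ester methyl 4-[(2S,3S)-3-[(3E)-5-acetoxy-3-methylpent-3-en-1-yl]-2-methyloxiran-2-yl]-3-oxobutanoate F1. Its preformed sodium enolate (NaH, THF) is added by syringe pump to Pd(PPh3)4/dppe in THF at 65 °C (2 mM). This is a stabilised-enolate Tsuji–Trost macrocyclisation in place of neutral enamine capture, and it comes back to the route at 10.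

Step 5 (transannular cyclisation; wrong alkene isomer from the C4 cation or attack by the carbonyl oxygen). The fallback sets out from 10. Cp2TiCl (from Cp2TiCl2 and Mn, THF, rt) opens the epoxide homolytically to the tertiary C10 radical, which adds across the ring to C5. The C4 radical is trapped by a second trivalent titanium centre and loses a β-hydrogen, giving the exocyclic alkene methyl (1S,5R,10S)-1-hydroxy-8-oxo-11,12,13-trinoreudesm-4(15)-ene-7-carboxylate F2. RhCl3·3H2O (cat.) in EtOH at 70 °C then moves the double bond into the ring. This radical route comes back at 11.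

Step 10 (C2 oxidation; the neighbouring acetoxy group deactivates C2 and the tertiary allylic C5–H competes). The fallback sets out from 16. PhSeCl in MeCN–H2O adds across the 3-ene to give the trans-diaxial hydroxy selenide methyl 1-acetoxy-4,11-dihydroxy-8-oxo-3-(phenylselanyl)eudesman-12-oate F3 (Se and 4-OH trans, 4-OH cis to the C10 methyl). H2O2/pyridine in CH2Cl2 at 0 °C causes selenoxide syn-elimination to the tertiary allylic alcohol methyl 1-acetoxy-4,11-dihydroxy-8-oxoeudesm-2-en-12-oate F4. Pyridinium chlorochromate [C5H5NH][CrO3Cl] in CH2Cl2 then effects the oxidative 1,3-transposition to the 3-en-2-one. This comes back to the route at 17.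

**Further compounds**
F1 | step 4 | methyl 4-[(2S,3S)-3-[(3E)-5-acetoxy-3-methylpent-3-en-1-yl]-2-methyloxiran-2-yl]-3-oxobutanoate | CC(=O)OC/C=C(\C)CC[C@@H]1O[C@@]1(C)CC(=O)CC(=O)OC
F2 | step 5 | methyl (1S,5R,10S)-1-hydroxy-8-oxo-11,12,13-trinoreudesm-4(15)-ene-7-carboxylate (C7 epimers) | COC(=O)C1C[C@@H]2C(=C)CC[C@H](O)[C@@]2(C)CC1=O
F3 | step 10 | methyl 1-acetoxy-4,11-dihydroxy-8-oxo-3-(phenylselanyl)eudesman-12-oate (Se and 4-OH trans-diaxial, 4-OH cis to the C10 methyl) | COC(=O)[C@@](C)(O)[C@H]1C[C@@H]2[C@](C)(O)[C@@H]([Se]c3ccccc3)C[C@H](OC(C)=O)[C@@]2(C)CC1=O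
F4 | step 10 | methyl 1-acetoxy-4,11-dihydroxy-8-oxoeudesm-2-en-12-oate (4-OH cis to the C10 methyl) | COC(=O)[C@@](C)(O)[C@H]1C[C@@H]2[C@](C)(O)C=C[C@H](OC(C)=O)[C@@]2(C)CC1=O
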